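**Plan**

- Retrosynthesis: the two O-benzyl groups and a ketone oxygen on the benzylic carbon attached to C3 are put back as helper groups. The lactone bonds C2–C3 and O1–C5 are then cut together, which removes CO2 and ties C3 to C5 as a cyclopropane. Further cuts are the ketone C–aryl bond, the cyclopropane bonds C3–C4 and C3–C5 (phosphonoacetate plus oxirane), and the aryl–CH2 bond (aryl Grignard plus epichlorohydrin).
- Enabling feature: C3, C4 and C5 of the γ-lactone are a contiguous three-carbon unit, and the exocyclic benzylic carbon on C3 can be carried as an aryl ketone. With a C3–C5 bond this is an acceptor cyclopropane: the unsubstituted C5 is electrophilic and C3 becomes an enolate on ring opening, so CO2 can supply C2 and O1 in a strain-releasing formal (3+2) cycloaddition.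
- Forward order: aryl Grignard + epichlorohydrin → benzyl oxirane → trans-cyclopropane ester → Weinreb amide → cyclopropyl aryl ketone → lactone ring (the only ring that is built; both arenes are bought) → removal of the ketone oxygen and the benzyl groups in one operation.
- Stereochemistry: C4 comes from (R)-epichlorohydrin, is inverted once in the cyclopropanation and is a spectator afterwards. C3 is set trans to C4 by equilibration through the β-keto lactone enol(ate) in the key step.

Key step: step 6

Assumption: the target is the trans-(3R,4R) lactone defined by the SMILES; compounds 1, 2, 6 and 9 (9 as a THF solution) are treated as commercial.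

**Route**

Step 1
Reactants: 1 4-bromo-1,2-bis(benzyloxy)benzene; 2 (R)-epichlorohydrin
Product: 4 (R)-1-[3,4-bis(benzyloxy)phenyl]-3-chloropropan-2-ol, via aryl Grignard reagent 3 (not isolated)
Conditions: Mg, I2 (cat.), THF, 40 °C; then 2, CuI (10 mol%), THF, −40 to −10 °C; then H2O
Reagents that add atoms: none
Why: Copper-catalysed Grignard opening of a terminal epoxide, in which the arylcopper species from 3 and CuI attacks the unsubstituted oxirane carbon of 2 faster than it displaces chloride, so the carbinol carbon is not a reacting centre and keeps the configuration of 2.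

Step 2
Reactants: 4 (R)-1-[3,4-bis(benzyloxy)phenyl]-3-chloropropan-2-ol
Product: 5 (R)-2-[3,4-bis(benzyloxy)benzyl]oxirane
Conditions: NaOH (2 M aq.), THF, 0 °C to rt
Reagents that add atoms: none
Why: Intramolecular Williamson etherification (3-exo-tet) of the chlorohydrin alkoxide at the primary C–Cl carbon, which leaves the stereocentre untouched.

Step 3
Reactants: 5 (R)-2-[3,4-bis(benzyloxy)benzyl]oxirane; 6 triethyl phosphonoacetate
Product: 7 ethyl (1S,2R)-2-[3,4-bis(benzyloxy)benzyl]cyclopropane-1-carboxylate
Conditions: 6 (2 equiv), NaH (2 equiv), DME, 0 °C to rt; then 5, 110 °C (sealed vessel)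
Reagents that add atoms: none
Why: Wadsworth–Emmons cyclopropanation, in which the phosphonate carbanion opens the oxirane at CH2, the phosphoryl group moves from carbon to the new alkoxide, and the resulting ester enolate displaces the secondary phosphate by 3-exo-tet SN2 with inversion (this fixes the benzyl-bearing carbon), while the ester takes the trans position in the less crowded transition state.

Step 4
Reactants: 7 ethyl (1S,2R)-2-[3,4-bis(benzyloxy)benzyl]cyclopropane-1-carboxylate
Product: 8 (1S,2R)-2-[3,4-bis(benzyloxy)benzyl]-N-methoxy-N-methylcyclopropane-1-carboxamide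
Conditions: MeNH(OMe)·HCl (1.5 equiv), i-PrMgCl (3 equiv), THF, −20 to 0 °C
Reagents that add atoms: N,O-dimethylhydroxylamine hydrochloride, CNOC.Cl
Why: Weinreb amide formation by direct aminolysis of the ester with the chloromagnesium amide of N,O-dimethylhydroxylamine; the ring stereocentres are not involved and the trans arrangement is in any case the favoured one.

Step 5
Reactants: 8 (1S,2R)-2-[3,4-bis(benzyloxy)benzyl]-N-methoxy-N-methylcyclopropane-1-carboxamide; 9 3,4-dimethoxyphenylmagnesium bromide
Product: 10 [(1S,2R)-2-[3,4-bis(benzyloxy)benzyl]cyclopropyl](3,4-dimethoxyphenyl)methanone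
Conditions: 9 (1.3 equiv, 0.5 M in THF), THF, 0 °C to rt; then H2O/aq. NH4Cl
Reagents that add atoms: none
Why: Weinreb ketone synthesis, in which the magnesium-chelated tetrahedral adduct persists until work-up so that one aryl group is delivered and no tertiary alcohol forms; no stereocentre reacts.

Step 6
Reactants: 10 [(1S,2R)-2-[3,4-bis(benzyloxy)benzyl]cyclopropyl](3,4-dimethoxyphenyl)methanone
Product: 13 (3S,4R)-4-[3,4-bis(benzyloxy)benzyl]-3-(3,4-dimethoxybenzoyl)dihydrofuran-2(3H)-one, via iodomagnesium enolate 11 (not isolated), via magnesium keto carboxylate 12 (not isolated)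
Conditions: MgI2 (1.5 equiv), CO2 (30 bar), MeCN, 60 °C (autoclave); then dilute aq. HCl
Reagents that add atoms: carbon dioxide, O=C=O
Why: Proposed new method: MgI2 binds the aryl ketone oxygen and iodide opens the activated cyclopropane by SN2 attack at the unsubstituted ring CH2 (the future C5) to give the γ-iodo magnesium enolate 11; its enolate carbon (the future C3) adds to CO2 to give the chelated magnesium β-keto carboxylate 12, whose carboxylate oxygen displaces the primary iodide to close the lactone and return MgI2, so the cyclopropane takes up CO2 in a formal (3+2) cycloaddition driven by release of ring strain. The closest known reaction types are the iodide/Lewis acid ring opening of cyclopropyl ketones to enolates that are trapped by aldehydes, the MgI2-mediated (3+2) ring expansion of acceptor cyclopropanes with imines, and the magnesium-mediated carboxylation of ketone enolates with CO2; only CO2 as the two-atom partner is new. The γ-lactone is the only ring closed, by 5-exo-tet O-alkylation of the carboxylate. C4 is not a reacting centre and is carried over from 10, whereas C3 lies between two carbonyl groups, epimerises through the enol(ate) and should settle trans to the C4 benzyl group under thermodynamic control. The step needs iodide to attack the CH2 and not the benzyl-bearing ring carbon, which the SN2 preference for the unhindered primary carbon and the faster lactonisation of the primary iodide (ring opening being reversible) should secure. It also needs C-carboxylation to outrun O-alkylation of the enolate (Cloke–Wilson-type dihydrofuran), which CO2 pressure and the absence of amine base (the carboxylate is then the only anionic oxygen in 12) should secure.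

Step 7
Reactants: 13 (3S,4R)-4-[3,4-bis(benzyloxy)benzyl]-3-(3,4-dimethoxybenzoyl)dihydrofuran-2(3H)-one
Product: 14 (3R,4R)-4-(3,4-dihydroxybenzyl)-3-(3,4-dimethoxybenzyl)dihydrofuran-2(3H)-one
Conditions: H2 (3 bar), 10% Pd/C, AcOH, HClO4 (cat.), rt
Reagents that add atoms: none
Why: Catalytic benzylic hydrogenolysis, in which the aryl ketone (activated by the para-methoxy group) is reduced through the benzylic carbinol to CH2 under acid while both O-benzyl ethers are cleaved; neither C3 nor C4 is a reacting centre and trans is also the thermodynamic arrangement.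

**Compound list**

1 | 4-bromo-1,2-bis(benzyloxy)benzene | Brc1ccc(OCc2ccccc2)c(OCc2ccccc2)c1 | starting material
2 | (R)-epichlorohydrin | ClC[C@H]1CO1 | starting material
3 | 3,4-bis(benzyloxy)phenylmagnesium bromide | Br[Mg]c1ccc(OCc2ccccc2)c(OCc2ccccc2)c1 | intermediate
4 | (R)-1-[3,4-bis(benzyloxy)phenyl]-3-chloropropan-2-ol | ClC[C@H](O)Cc1ccc(OCc2ccccc2)c(OCc2ccccc2)c1 | intermediate
5 | (R)-2-[3,4-bis(benzyloxy)benzyl]oxirane | C(c1ccc(OCc2ccccc2)c(OCc2ccccc2)c1)[C@@H]1CO1 | intermediate
6 | triethyl phosphonoacetate | CCOC(=O)CP(=O)(OCC)OCC | starting material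
7 | ethyl (1S,2R)-2-[3,4-bis(benzyloxy)benzyl]cyclopropane-1-carboxylate (trans) | CCOC(=O)[C@H]1C[C@@H]1Cc1ccc(OCc2ccccc2)c(OCc2ccccc2)c1 | intermediate
8 | (1S,2R)-2-[3,4-bis(benzyloxy)benzyl]-N-methoxy-N-methylcyclopropane-1-carboxamide (trans) | CON(C)C(=O)[C@H]1C[C@@H]1Cc1ccc(OCc2ccccc2)c(OCc2ccccc2)c1 | intermediate
9 | 3,4-dimethoxyphenylmagnesium bromide | COc1ccc([Mg]Br)cc1OC | starting material
10 | [(1S,2R)-2-[3,4-bis(benzyloxy)benzyl]cyclopropyl](3,4-dimethoxyphenyl)methanone (trans) | COc1ccc(C(=O)[C@H]2C[C@@H]2Cc2ccc(OCc3ccccc3)c(OCc3ccccc3)c2)cc1OC | intermediate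
11 | iodomagnesium (3R)-4-[3,4-bis(benzyloxy)phenyl]-1-(3,4-dimethoxyphenyl)-3-(iodomethyl)but-1-en-1-olate (enolate geometry not defined) | COc1ccc(C(O[Mg]I)=C[C@H](CI)Cc2ccc(OCc3ccccc3)c(OCc3ccccc3)c2)cc1OC | intermediate
12 | iodomagnesium (3R)-4-[3,4-bis(benzyloxy)phenyl]-2-(3,4-dimethoxybenzoyl)-3-(iodomethyl)butanoate (C2 not defined) | COc1ccc(C(=O)C(C(=O)O[Mg]I)[C@H](CI)Cc2ccc(OCc3ccccc3)c(OCc3ccccc3)c2)cc1OC | intermediate
13 | (3S,4R)-4-[3,4-bis(benzyloxy)benzyl]-3-(3,4-dimethoxybenzoyl)dihydrofuran-2(3H)-one (trans) | COc1ccc(C(=O)[C@H]2C(=O)OC[C@@H]2Cc2ccc(OCc3ccccc3)c(OCc3ccccc3)c2)cc1OC | intermediate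
14 | (3R,4R)-4-(3,4-dihydroxybenzyl)-3-(3,4-dimethoxybenzyl)dihydrofuran-2(3H)-one (trans) | COc1ccc(C[C@H]2C(=O)OC[C@@H]2Cc2ccc(O)c(O)c2)cc1OC | target

**Count and risks**

Total step count: 7. Longest linear sequence: 7 steps (from 1 to 14).

Steps most likely to fail:

1. Step 6 (new method). Iodide may open the cyclopropane at the benzyl-bearing carbon, the enolate may be O-alkylated to a dihydrofuran before it is carboxylated, or CO2 uptake may stall at the cyclopropane/iodo enolate equilibrium. Fallback with known chemistry, setting out from 2 and the Grignard reagent 3 and returning at 13: 2 is condensed with dimethyl malonate (NaOMe, MeOH, reflux; cyclopropanation then lactonisation) to give methyl (1S,5R)-2-oxo-3-oxabicyclo[3.1.0]hexane-1-carboxylate F1. CuI-catalysed homoconjugate addition of 3 at the cyclopropane CH2 (THF, −30 °C) gives methyl (4R)-4-[3,4-bis(benzyloxy)benzyl]-2-oxotetrahydrofuran-3-carboxylate F2. Krapcho demethoxycarbonylation (LiCl, wet DMSO, 140 °C) gives (R)-4-[3,4-bis(benzyloxy)benzyl]dihydrofuran-2(3H)-one F3. Its lithium enolate (LiN(SiMe3)2, 2.2 equiv, THF, −78 °C) is C-acylated with 3,4-dimethoxybenzoyl chloride anti to the C4 substituent, which gives 13.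

2. Step 3. The hot, basic conditions may isomerise the benzylic oxirane to an allylic alcohol, or the secondary phosphate intermediate may eliminate towards the arene instead of closing the three-membered ring. Fallback setting out from 5 and returning at 10 (7 and 8 are bypassed): LiCH2CN (n-BuLi, MeCN, THF, −78 °C) opens the oxirane at CH2 to give (S)-5-[3,4-bis(benzyloxy)phenyl]-4-hydroxypentanenitrile F4. TsCl in pyridine gives (S)-1-[3,4-bis(benzyloxy)phenyl]-4-cyanobutan-2-yl 4-methylbenzenesulfonate F5. NaN(SiMe3)2 (THF, −78 to 0 °C) closes the ring by 3-exo-tet displacement with inversion to give (1S,2R)-2-[3,4-bis(benzyloxy)benzyl]cyclopropane-1-carbonitrile F6. Addition of 9 to the nitrile and hydrolysis of the ketimine with aq. HCl gives 10. The cis/trans composition at the carbonyl-bearing ring carbon does not matter, because that carbon is planarised in step 6.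

3. Step 7. The reduction may stop at the benzylic carbinol, or acid may dehydrate the carbinol to the α-benzylidene lactone, whose unselective hydrogenation would erode the trans relationship at C3. Fallback setting out from 13 and returning at 14: ionic deoxygenation with Et3SiH (3 equiv) in CF3CO2H/CH2Cl2 (0 °C to rt; hydride transfer to the para-methoxy-stabilised benzylic cation, with no metal surface) gives (3R,4R)-4-[3,4-bis(benzyloxy)benzyl]-3-(3,4-dimethoxybenzyl)dihydrofuran-2(3H)-one F7. Neutral hydrogenolysis of the two benzyl ethers (H2, 1 bar, Pd/C, EtOAc/EtOH) then gives 14.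

**Further compounds**

F1 | step 6 | methyl (1S,5R)-2-oxo-3-oxabicyclo[3.1.0]hexane-1-carboxylate | COC(=O)[C@]12C[C@H]1COC2=O
F2 | step 6 | methyl (4R)-4-[3,4-bis(benzyloxy)benzyl]-2-oxotetrahydrofuran-3-carboxylate (C3 epimers) | COC(=O)C1C(=O)OC[C@@H]1Cc1ccc(OCc2ccccc2)c(OCc2ccccc2)c1
F3 | step 6 | (R)-4-[3,4-bis(benzyloxy)benzyl]dihydrofuran-2(3H)-one | O=C1OC[C@H](Cc2ccc(OCc3ccccc3)c(OCc3ccccc3)c2)C1
F4 | step 3 | (S)-5-[3,4-bis(benzyloxy)phenyl]-4-hydroxypentanenitrile | N#CCC[C@H](O)Cc1ccc(OCc2ccccc2)c(OCc2ccccc2)c1
F5 | step 3 | (S)-1-[3,4-bis(benzyloxy)phenyl]-4-cyanobutan-2-yl 4-methylbenzenesulfonate | N#CCC[C@H](OS(=O)(=O)c1ccc(C)cc1)Cc1ccc(OCc2ccccc2)c(OCc2ccccc2)c1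
F6 | step 3 | (1S,2R)-2-[3,4-bis(benzyloxy)benzyl]cyclopropane-1-carbonitrile | N#C[C@H]1C[C@@H]1Cc1ccc(OCc2ccccc2)c(OCc2ccccc2)c1
F7 | step 7 | (3R,4R)-4-[3,4-bis(benzyloxy)benzyl]-3-(3,4-dimethoxybenzyl)dihydrofuran-2(3H)-one | COc1ccc(C[C@H]2C(=O)OC[C@@H]2Cc2ccc(OCc3ccccc3)c(OCc3ccccc3)c2)cc1OC
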